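The route rests on disconnecting ring A at the bond between quaternary C4 and ring-fusion C5 (labdane numbering), the bond that starts a head-to-tail polyene cyclisation. The feature used is the isoprenoid register of C4 (methyl plus oxidised C18), C5, C10, C9 and the C8 carbinol. In one operation a Lewis acid zips an acyclic (E,E)-farnesylacetone epoxide, whose oxirane carries the future C18 as a silyloxymethyl group, into rings A and B and a temporary dihydropyran, setting C4, C5, C10, C9 and C8 from one Sharpless-derived oxirane. Afterwards the surplus 3-hydroxyl is removed, the C18 hydroxyl relays oxidation to C6 through a lactone, and the butenolide is condensed on last.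

Key step: step 4

Remark 1: labdane numbering is used for all cyclised compounds (decalin C1–C10, side chain C11–C16, C17 on C8, C18 = 4α carbon, C19 = 4β methyl, C20 on C10), in the normal series (5α-H, 9α-H, 10β-methyl).
Remark 2: isomerically pure (5E,9E)-farnesylacetone is assumed to be purchasable.
Remark 3: the ketal carbon C13 in 8–11 and the lactol carbon in 15 are transient centres, carried as epimer mixtures.

Step 1
Reactants: 1 (5E,9E)-farnesylacetone
Product: 2 (5E,9E,13E)-15-hydroxy-6,10,14-trimethylpentadeca-5,9,13-trien-2-one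
Conditions: SeO2 (cat.), t-BuOOH, salicylic acid (cat.), CH2Cl2, 0 °C to rt, run to partial conversion
Reagents that add atoms: tert-butyl hydroperoxide, CC(C)(C)OO
Why: Riley-type allylic oxidation (ene reaction, then [2,3]-sigmatropic shift) should be fastest at the least hindered terminal trisubstituted alkene and give the (E)-primary allylic alcohol; no stereocentre is formed.

Step 2
Reactants: 2 (E)-allylic alcohol
Product: 3 (5E,9E)-12-[(2S,3S)-3-(hydroxymethyl)-3-methyloxiran-2-yl]-6,10-dimethyldodeca-5,9-dien-2-one
Conditions: Ti(OiPr)4 (cat.), L-(+)-diethyl tartrate (cat.), t-BuOOH, 4 Å molecular sieves, CH2Cl2, −20 °C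
Reagents that add atoms: tert-butyl hydroperoxide, CC(C)(C)OO
Why: Sharpless asymmetric epoxidation touches only the alkene of the allylic alcohol, and the L-(+)-tartrate catalyst delivers oxygen to the face that gives the (2S,3S)-oxirane (future C3 and C4) under catalyst control.

Step 3
Reactants: 3 epoxy alcohol
Product: 4 (5E,9E)-12-[(2S,3S)-3-(tert-butyldimethylsilyloxymethyl)-3-methyloxiran-2-yl]-6,10-dimethyldodeca-5,9-dien-2-one
Conditions: TBSCl, imidazole, DMF, rt
Reagents that add atoms: tert-butyldimethylsilyl chloride, CC(C)(C)[Si](C)(C)Cl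
Why: Silyl ether formation caps the primary hydroxyl so that it cannot divert the Lewis acid of step 4; no stereocentre changes.

Step 4
Reactants: 4 silyl-protected epoxy dienone
Product: 5 18-(tert-butyldimethylsilyloxy)-8α,13-epoxy-14,15-dinorlabd-12-en-3β-ol
Conditions: MeAlCl2 (2 equiv), CH2Cl2, −78 °C
Reagents that add atoms: none
Why: MeAlCl2 activates the oxirane, and ionisation of its tertiary C4–O bond is assisted by the C5=C10 alkene, so C5 attacks C4 with inversion while C10 is attacked by C9 of the C8=C9 alkene and the C8 cation is captured by the ketone oxygen, the oxocarbenium ion then losing H12 to give the enol ether. The closest known reaction type is the Lewis-acid-promoted epoxy-polyene cyclisation with carbonyl-oxygen termination. Ring A closes 6-endo at the more substituted oxirane carbon (C4–C5), ring B closes 6-endo-trig (C9–C10), and the dihydropyran closes by six-membered oxygen capture of the C8 cation (C8–O). C4 is set by inversion of the Sharpless-derived oxirane carbon (the E-disposed CH2OTBS ends equatorial, 4α), C3 is carried over unchanged (3β-OH), the trans C5/C10 and the C9/C8 centres arise from anti addition across the two E-alkenes in a chair–chair fold, and the absolute sense of the fold follows from the oxirane. The step needs initiation at the epoxide only and 6-endo instead of 5-exo opening, which the tertiary oxirane carbon and the low temperature should secure, and a clean termination, which the internal ketone oxygen secures.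

Step 5
Reactants: 5 tricyclic 3β-alcohol
Product: 6 O-[18-(tert-butyldimethylsilyloxy)-8α,13-epoxy-14,15-dinorlabd-12-en-3β-yl] imidazole-1-carbothioate
Conditions: 1,1'-thiocarbonyldiimidazole, DMAP (cat.), ClCH2CH2Cl, 70 °C
Reagents that add atoms: 1,1'-thiocarbonyldiimidazole, S=C(n1ccnc1)n1ccnc1
Why: Thioacylation of the equatorial secondary hydroxyl gives the thiocarbonyl derivative needed for Barton–McCombie deoxygenation under neutral conditions that spare the enol ether and the silyl ether.

Step 6
Reactants: 6 thiocarbonyl imidazolide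
Product: 7 18-(tert-butyldimethylsilyloxy)-8α,13-epoxy-14,15-dinorlabd-12-ene
Conditions: Bu3SnH, AIBN (cat.), toluene, 110 °C
Reagents that add atoms: none
Why: Barton–McCombie deoxygenation (stannyl radical addition to C=S, β-scission to the secondary C3 radical, hydrogen transfer from Bu3SnH) removes the surplus 3-oxygen; the C3 stereocentre is erased and no other centre is touched.

Step 7
Reactants: 7 deoxygenated enol ether
Product: 8 13-methoxy-8α,13-epoxy-14,15-dinorlabdan-18-ol
Conditions: camphorsulfonic acid (cat.), MeOH, 0 °C to rt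
Reagents that add atoms: methanol, CO
Why: Acid-catalysed methanolysis should cleave the primary silyl ether and, in the same flask, add methanol to the enol ether (oxocarbenium capture) to give the cyclic methyl ketal, which masks the tertiary 8-oxygen and the C13 carbonyl during the oxidations that follow.

Step 8
Reactants: 8 primary alcohol
Product: 10 13-methoxy-6α,18:8α,13-diepoxy-14,15-dinorlabdane, via C18 hypoiodite 9 (not isolated)
Conditions: PhI(OAc)2, I2, NaHCO3 (solid), cyclohexane, tungsten lamp, 40 °C
Reagents that add atoms: none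
Why: In this Suárez hypoiodite reaction the C18 alkoxyl radical should abstract the peri-disposed equatorial 6α-hydrogen through a chair-like six-membered transition state (1,5-hydrogen transfer), and oxidation of the C6 radical with closure by the tethered oxygen can only give the 6α C–O bond.

Step 9
Reactants: 10 cyclic ether
Product: 12 8α-hydroxy-13-oxo-14,15-dinorlabdan-18,6α-olide, via ketal lactone 11 (not isolated)
Conditions: RuCl3·xH2O (cat.), NaIO4, EtOAc/MeCN/H2O, rt; then 1 M HCl, THF, rt
Reagents that add atoms: sodium periodate, [Na+].[O-]I(=O)(=O)=O; water, O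
Why: RuO4 made in the flask oxidises the less hindered methylene next to the ether oxygen (C18) to the γ-lactone without touching a stereocentre, and dilute acid then hydrolyses the methyl ketal to the 8α-hydroxy methyl ketone.

Step 10
Reactants: 12 hydroxy keto lactone; 13 triethyl phosphonoacetate
Product: 14 ethyl (13E)-8α-hydroxy-18-oxo-6α,18-epoxylabd-13-en-15-oate
Conditions: NaH, THF, 0 °C to 60 °C (phosphonate in slight excess over base)
Reagents that add atoms: none
Why: Horner–Wadsworth–Emmons olefination of the methyl ketone should favour the (E)-trisubstituted enoate (ester trans to the C12 chain), with the minor (Z)-isomer to be removed by chromatography; the lactone has no α-hydrogen and resists the stabilised anion.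

Step 11
Reactants: 14 enoate lactone
Product: 15 (13E)-6α,18-epoxylabd-13-ene-8α,15,18-triol (lactol)
Conditions: i-Bu2AlH, CH2Cl2, −78 °C; aq. potassium sodium tartrate work-up
Reagents that add atoms: none
Why: DIBAL reduction at low temperature should take the enoate to the allylic alcohol and stop the hindered γ-lactone at the lactol (stable aluminium hemiacetal), which unmasks C18 at the aldehyde level without any hydroxide.

Step 12
Reactants: 15 lactol diol
Product: 16 (13E)-6α,8α,15-trihydroxylabd-13-en-18-oic acid
Conditions: NaClO2, NaH2PO4, 2-methyl-2-butene, t-BuOH/H2O, rt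
Reagents that add atoms: sodium chlorite, [Na+].[O-]Cl=O
Why: Pinnick oxidation of the open hydroxy-aldehyde form of the lactol gives the C18 acid and frees the 6α-hydroxyl; chlorite leaves the allylic alcohol alone and the scavenger protects the alkene.

Step 13
Reactants: 16 trihydroxy acid
Product: 17 (13E)-6α,8α-dihydroxy-15-oxolabd-13-en-18-oic acid
Conditions: MnO2, CH2Cl2, rt
Reagents that add atoms: none
Why: MnO2 oxidises only the allylic primary alcohol and should give the (E)-enal with the alkene geometry retained.

Step 14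
Reactants: 17 hydroxy acid enal; 18 4-methylfuran-2(5H)-one
Product: 23 CNP0145461.1, via 4-methyl-2-(trimethylsilyloxy)furan 19 (not isolated), via tris(trimethylsilyl) enal 20 (not isolated), via silylated aldol adduct 21 (not isolated), via tris(trimethylsilyl) dienyl butenolide 22 (not isolated)
Conditions: 18, Et3N, Me3SiOTf (excess), CH2Cl2, 0 °C; then 17, −78 °C to −20 °C; DBU, −20 °C to rt; 10% aq. citric acid, THF, 0 °C
Reagents that add atoms: none
Why: Vinylogous Mukaiyama aldol addition of the silyloxyfuran at its C5 to the silyl-activated enal, then DBU-induced E1cB loss of silanol, should give the thermodynamically preferred (Z)-ylidene butenolide (chain syn to the ring oxygen, away from the 4-methyl), and mild acid strips the transient trimethylsilyl groups while the 13E alkene is carried through.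

Compound list
1 | (5E,9E)-6,10,14-trimethylpentadeca-5,9,13-trien-2-one ((E,E)-farnesylacetone) | CC(=O)CC/C=C(\C)CC/C=C(\C)CCC=C(C)C | starting material
2 | (5E,9E,13E)-15-hydroxy-6,10,14-trimethylpentadeca-5,9,13-trien-2-one | CC(=O)CC/C=C(\C)CC/C=C(\C)CC/C=C(\C)CO | intermediate
3 | (5E,9E)-12-[(2S,3S)-3-(hydroxymethyl)-3-methyloxiran-2-yl]-6,10-dimethyldodeca-5,9-dien-2-one | CC(=O)CC/C=C(\C)CC/C=C(\C)CC[C@@H]1O[C@@]1(C)CO | intermediate
4 | tert-butyldimethylsilyl ether of 3 | CC(=O)CC/C=C(\C)CC/C=C(\C)CC[C@@H]1O[C@@]1(C)CO[Si](C)(C)C(C)(C)C | intermediate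
5 | 18-(tert-butyldimethylsilyloxy)-8α,13-epoxy-14,15-dinorlabd-12-en-3β-ol | CC1=CC[C@@H]2[C@@]3(C)CC[C@H](O)[C@@](C)(CO[Si](C)(C)C(C)(C)C)[C@@H]3CC[C@@]2(C)O1 | intermediate
6 | 3β-O-(imidazol-1-ylthiocarbonyl) derivative of 5 | CC1=CC[C@@H]2[C@@]3(C)CC[C@H](OC(=S)n4ccnc4)[C@@](C)(CO[Si](C)(C)C(C)(C)C)[C@@H]3CC[C@@]2(C)O1 | intermediate
7 | 18-(tert-butyldimethylsilyloxy)-8α,13-epoxy-14,15-dinorlabd-12-ene | CC1=CC[C@@H]2[C@@]3(C)CCC[C@@](C)(CO[Si](C)(C)C(C)(C)C)[C@@H]3CC[C@@]2(C)O1 | intermediate
8 | 13-methoxy-8α,13-epoxy-14,15-dinorlabdan-18-ol (C13 epimers) | COC1(C)CC[C@@H]2[C@@]3(C)CCC[C@@](C)(CO)[C@@H]3CC[C@@]2(C)O1 | intermediate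
9 | C18 hypoiodite of 8 | COC1(C)CC[C@@H]2[C@@]3(C)CCC[C@@](C)(COI)[C@@H]3CC[C@@]2(C)O1 | intermediate (not isolated)
10 | 13-methoxy-6α,18:8α,13-diepoxy-14,15-dinorlabdane | COC1(C)CC[C@@H]2[C@@]3(C)CCC[C@]4(C)[C@@H]3[C@@H](OC4)C[C@@]2(C)O1 | intermediate
11 | 13-methoxy-8α,13-epoxy-14,15-dinorlabdan-18,6α-olide | COC1(C)CC[C@@H]2[C@@]3(C)CCC[C@]4(C)[C@@H]3[C@@H](OC4=O)C[C@@]2(C)O1 | intermediate (not isolated)
12 | 8α-hydroxy-13-oxo-14,15-dinorlabdan-18,6α-olide | CC(=O)CC[C@@H]1[C@@]2(C)CCC[C@]3(C)[C@@H]2[C@@H](OC3=O)C[C@@]1(C)O | intermediate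
13 | triethyl phosphonoacetate | CCOC(=O)CP(=O)(OCC)OCC | starting material
14 | ethyl (13E)-8α-hydroxy-18-oxo-6α,18-epoxylabd-13-en-15-oate | CCOC(=O)/C=C(\C)CC[C@@H]1[C@@]2(C)CCC[C@]3(C)[C@@H]2[C@@H](OC3=O)C[C@@]1(C)O | intermediate
15 | (13E)-6α,18-epoxylabd-13-ene-8α,15,18-triol (lactol, C18 epimers) | OC/C=C(\C)CC[C@@H]1[C@@]2(C)CCC[C@]3(C)[C@@H]2[C@@H](OC3O)C[C@@]1(C)O | intermediate
16 | (13E)-6α,8α,15-trihydroxylabd-13-en-18-oic acid | OC/C=C(\C)CC[C@@H]1[C@@]2(C)CCC[C@@](C)(C(=O)O)[C@@H]2[C@@H](O)C[C@@]1(C)O | intermediate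
17 | (13E)-6α,8α-dihydroxy-15-oxolabd-13-en-18-oic acid | O=C/C=C(\C)CC[C@@H]1[C@@]2(C)CCC[C@@](C)(C(=O)O)[C@@H]2[C@@H](O)C[C@@]1(C)O | intermediate
18 | 4-methylfuran-2(5H)-one | CC1=CC(=O)OC1 | starting material
19 | 4-methyl-2-(trimethylsilyloxy)furan | C[Si](C)(C)Oc1cc(C)co1 | intermediate (not isolated)
20 | trimethylsilyl (13E)-15-oxo-6α,8α-bis(trimethylsilyloxy)labd-13-en-18-oate | O=C/C=C(\C)CC[C@@H]1[C@@]2(C)CCC[C@@](C)(C(=O)O[Si](C)(C)C)[C@@H]2[C@@H](O[Si](C)(C)C)C[C@@]1(C)O[Si](C)(C)C | intermediate (not isolated)
21 | silylated aldol adduct, 15-(3-methyl-5-oxo-2,5-dihydrofuran-2-yl)-15-(trimethylsilyloxy) derivative of 20 (new centres as mixture) | CC1=CC(=O)OC1C(O[Si](C)(C)C)/C=C(\C)CC[C@@H]1[C@@]2(C)CCC[C@@](C)(C(=O)O[Si](C)(C)C)[C@@H]2[C@@H](O[Si](C)(C)C)C[C@@]1(C)O[Si](C)(C)C | intermediate (not isolated)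
22 | tris(trimethylsilyl) derivative of 23 | CC1=CC(=O)O/C1=C\C=C(/C)CC[C@@H]1[C@@]2(C)CCC[C@@](C)(C(=O)O[Si](C)(C)C)[C@@H]2[C@@H](O[Si](C)(C)C)C[C@@]1(C)O[Si](C)(C)C | intermediate (not isolated)
23 | CNP0145461.1, (13E)-6α,8α-dihydroxy-15-[(2Z)-3-methyl-5-oxofuran-2(5H)-ylidene]labd-13-en-18-oic acid | CC1=CC(=O)O/C1=C\C=C(/C)CC[C@@H]1[C@@]2(C)CCC[C@@](C)(C(=O)O)[C@@H]2[C@@H](O)C[C@@]1(C)O | target

Total step count: 14. Longest linear sequence: 14 steps (from 1).

Steps most likely to fail

Step 4 (key step). The electron-withdrawing silyloxymethyl group may slow ionisation at C4, so the activated oxirane could rearrange by hydride shift or open at C3 in a 5-exo mode, or the cascade could stop after one ring. Fallback, setting out from 4: homolytic opening of the oxirane with Cp2TiCl (trivalent titanium, from Cp2TiCl2 and Mn dust, THF, rt) would place a radical on C4 whatever the cation stability. Two 6-endo radical closures and loss of hydrogen from C17 would then give the bicyclic exocyclic alkene F1. This radical closure is not stereospecific at C4, so the 4α-silyloxymethyl epimer would have to be separated. Protonation of the 8(17)-alkene with p-TsOH (cat.) in benzene and capture of the C8 cation by the ketone oxygen would close the dihydropyran and come back to the route at 5.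

Step 8. β-Scission of the neopentyl-type alkoxyl radical (loss of formaldehyde) may outrun the 1,5-hydrogen transfer, and iodine with acetic acid may strip the ketal. Fallback, setting out from 8: oxidise the primary alcohol to the carboxylic acid F2 (TEMPO, NaOCl, NaClO2, pH 6.7 phosphate buffer). The carboxylate then directs a γ-C–H lactonisation (Mn(OTf)2 complex of a PDP-type ligand, divalent manganese, H2O2, fluorinated alcohol), which should engage the same peri 6α-hydrogen. This comes back to the route at 11.

Step 14. The enal may be converted to a silyl dienol ether or be γ-deprotonated (E/Z scrambling at C13), and addition of the hindered silyloxyfuran or the elimination may stall. Fallback, setting out from 17: Ohira–Bestmann homologation (dimethyl (1-diazo-2-oxopropyl)phosphonate, K2CO3, MeOH) would give the terminal enyne F3. Tandem Sonogashira coupling and 5-exo-dig lactonisation with (Z)-3-iodobut-2-enoic acid (Pd(PPh3)4, zerovalent palladium, copper iodide CuI, Et3N, MeCN) would then build the (Z)-ylidene butenolide directly and arrive at 23.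

Further compounds
F1 | step 4 | 18-(tert-butyldimethylsilyloxy)-3β-hydroxy-14,15-dinorlabd-8(17)-en-13-one | CC(=O)CC[C@@H]1[C@@]2(C)CC[C@H](O)[C@@](C)(CO[Si](C)(C)C(C)(C)C)[C@@H]2CCC1=C
F2 | step 8 | 13-methoxy-8α,13-epoxy-14,15-dinorlabdan-18-oic acid | COC1(C)CC[C@@H]2[C@@]3(C)CCC[C@@](C)(C(=O)O)[C@@H]3CC[C@@]2(C)O1
F3 | step 14 | (13E)-14-ethynyl-6α,8α-dihydroxy-15-norlabd-13-en-18-oic acid | C#C/C=C(\C)CC[C@@H]1[C@@]2(C)CCC[C@@](C)(C(=O)O)[C@@H]2[C@@H](O)C[C@@]1(C)O
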